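**Retrosynthetic overview**
1. Integric acid ⇒ its C1 tert-butyl ester; the 2-formylvinyl arm at C7 ⇒ a C7 allyl group (oxidative cleavage, then α-methylenation); the C4–O ester bond ⇒ axial allylic alcohol + (2E,4S)-2,4-dimethyloct-2-enoic acid.
2. C4–OH ⇒ γ-hydroxylation of the silyl dienol ether of the octalenone; C1 stereocentre ⇒ conjugate reduction/protonation of a cyclohex-1-enecarboxylate; C7 ⇒ α′-allylation.
3. Key disconnection: the cyclohexenecarboxylate ring A ⇒ one-carbon ring expansion of the cyclopentanone of (S)-Hajos–Parrish ketone with tert-butyl diazoacetate (diazo-aldol, then 1,2-shift of the quaternary ring carbon in a vinyl cation, hydride quench).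
4. Ring order: ring B (the enone ring with the quaternary methyl centre) first, by proline-catalysed Robinson annulation of 2-methylcyclopentane-1,3-dione with methyl vinyl ketone; ring A second, by expansion of the five-membered ring.
5. Side-chain acid ⇒ Wittig olefination of (S)-2-methylhexanal ⇐ copper-catalysed propylation of (R)-3-bromo-2-methylpropan-1-ol.

Assumption: locants in the text follow the naphthalene numbering of the product names (C1 carries the carboxyl group, C4 the ester oxygen, C7 the three-carbon arm, C8a the methyl group).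

**Route**

Step 1
Reactants: 1 2-methylcyclopentane-1,3-dione; 2 but-3-en-2-one (methyl vinyl ketone)
Product: 5 (7aS)-7a-methyl-2,3,7,7a-tetrahydro-1H-indene-1,5(6H)-dione (Hajos–Parrish ketone), via triketone 3 (not isolated), via ketol 4 (not isolated)
Conditions: 2 (1.5 equiv), AcOH (cat.), H2O, 75 °C; evaporate; L-proline (3 mol %), DMF, 20 °C, 24 h; then H2SO4 (cat.), 95 °C; recrystallize
Reagents that add atoms: none
Why: Michael addition followed by the proline-catalysed Hajos–Parrish enamine aldol desymmetrization and acid dehydration is a Robinson annulation in which the (S)-proline enamine closes onto one enantiotopic ring carbonyl and sets the quaternary (7aS) centre.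

Step 2
Reactants: 5 (7aS)-7a-methyl-2,3,7,7a-tetrahydro-1H-indene-1,5(6H)-dione
Product: 6 tert-butyl 2-diazo-2-[(1S,7aS)-1-hydroxy-7a-methyl-5-oxo-2,3,5,6,7,7a-hexahydro-1H-inden-1-yl]acetate
Conditions: tert-butyl diazoacetate (1.1 equiv), LiN(i-Pr)2 (1.1 equiv), THF, −78 °C; then 5, −78 °C, 1 h; AcOH quench at −78 °C
Reagents that add atoms: tert-butyl diazoacetate, CC(C)(C)OC(=O)C=[N+]=[N-]
Why: Aldol-type 1,2-addition of the lithiated diazoester goes to the saturated cyclopentanone, which is more electrophilic than the conjugated enone carbonyl (the same preference as in hydride reduction of this diketone), from the face opposite the angular methyl group, and the (1S) carbinol configuration is erased in the next step.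

Step 3
Reactants: 6 tert-butyl 2-diazo-2-[(1S,7aS)-1-hydroxy-7a-methyl-5-oxo-2,3,5,6,7,7a-hexahydro-1H-inden-1-yl]acetate
Product: 7 tert-butyl (8aS)-8a-methyl-6-oxo-3,4,6,7,8,8a-hexahydronaphthalene-1-carboxylate
Conditions: Sc(OTf)3 (10 mol %), Et3SiH (4 equiv), CH2Cl2, −40 → 0 °C, slow addition of 6
Reagents that add atoms: none
Why: Proposed new method: Sc(OTf)3 ionizes the tertiary hydroxyl β to the diazo carbon to a vinyldiazonium ion, loss of N2 gives a linear vinyl cation destabilized by the adjacent ester, and this drives a 1,2-shift of the ring bond from the quaternary carbon C7a (the better σ-donor, whose migration also relieves the congested C1–C7a junction) onto the cationic carbon, so the cyclopentane expands to a cyclohex-1-enyl cation that takes hydride from Et3SiH faster than the enone can be reduced at this temperature, which excises the carbonyl oxygen, places the ester-bearing carbon next to the quaternary centre and touches no stereocentre (the migrating carbon moves with retention); the closest known reaction type is the Lewis-acid-promoted vinyl-cation ring expansion of β-hydroxy-α-diazo carbonyl compounds, known with termination by C–H insertion or by arene or nitrile capture, whereas hydride termination by a silane and migration of a quaternary ring carbon in a hydrindenone have not been described.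

Step 4
Reactants: 7 tert-butyl (8aS)-8a-methyl-6-oxo-3,4,6,7,8,8a-hexahydronaphthalene-1-carboxylate
Product: 8 tert-butyl (7R,8aS)-8a-methyl-6-oxo-7-(prop-2-en-1-yl)-3,4,6,7,8,8a-hexahydronaphthalene-1-carboxylate
Conditions: LiN(i-Pr)2 (1.1 equiv), THF, −78 °C; then allyl bromide (1.5 equiv), DMPU, −78 → −30 °C
Reagents that add atoms: allyl bromide, C=CCBr
Why: Kinetic deprotonation removes an α′ proton at C7 rather than a γ proton, and SN2 allylation of the cross-conjugated lithium enolate occurs anti to the axial angular methyl group to give the equatorial (7R) allyl ketone, which is also the thermodynamically preferred epimer.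

Step 5
Reactants: 8 tert-butyl (7R,8aS)-8a-methyl-6-oxo-7-(prop-2-en-1-yl)-3,4,6,7,8,8a-hexahydronaphthalene-1-carboxylate
Product: 9 tert-butyl (7R,8aS)-6-[(tert-butyldimethylsilyl)oxy]-8a-methyl-7-(prop-2-en-1-yl)-3,7,8,8a-tetrahydronaphthalene-1-carboxylate
Conditions: TBSOTf (1.2 equiv), Et3N (3 equiv), CH2Cl2, −78 → 0 °C, 30 min
Reagents that add atoms: tert-butyldimethylsilyl trifluoromethanesulfonate (TBSOTf), CC(C)(C)[Si](C)(C)OS(=O)(=O)C(F)(F)F
Why: Soft enolization with silyl triflate and amine under equilibrating conditions gives the linearly conjugated (thermodynamic) silyl dienol ether by loss of a γ proton from C4, which masks the enone against electron transfer and arms C4 for oxidation, while the brief cold exposure spares the tert-butyl ester.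

Step 6
Reactants: 9 tert-butyl (7R,8aS)-6-[(tert-butyldimethylsilyl)oxy]-8a-methyl-7-(prop-2-en-1-yl)-3,7,8,8a-tetrahydronaphthalene-1-carboxylate
Product: 10 tert-butyl (1S,7R,8aR)-6-[(tert-butyldimethylsilyl)oxy]-8a-methyl-7-(prop-2-en-1-yl)-1,2,3,7,8,8a-hexahydronaphthalene-1-carboxylate
Conditions: SmI2 (2.5 equiv), HMPA, t-BuOH (2.5 equiv), THF, −78 °C
Reagents that add atoms: none
Why: SmI2 conjugate reduction (two single-electron transfers with protonation) acts only on the α,β-unsaturated ester because the silyloxydiene and the isolated alkene are not reducible, and the samarium enolate is protonated at C1 on the α face anti to the axial C8a methyl group, which places the ester equatorial and cis to the methyl group (1S).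

Step 7
Reactants: 10 tert-butyl (1S,7R,8aR)-6-[(tert-butyldimethylsilyl)oxy]-8a-methyl-7-(prop-2-en-1-yl)-1,2,3,7,8,8a-hexahydronaphthalene-1-carboxylate
Product: 11 tert-butyl (1S,4R,7R,8aR)-4-hydroxy-8a-methyl-6-oxo-7-(prop-2-en-1-yl)-1,2,3,4,6,7,8,8a-octahydronaphthalene-1-carboxylate
Conditions: mCPBA (1.05 equiv), NaHCO3, CH2Cl2, −20 → 0 °C; aq. Na2S2O3/NaHCO3 work-up
Reagents that add atoms: mCPBA (3-chloroperoxybenzoic acid), OOC(=O)c1cccc(Cl)c1
Why: In this vinylogous Rubottom oxidation the peracid transfers oxygen to the γ terminus C4 of the silyloxydiene along the axial trajectory on the β face, as in the 6β-hydroxylation of steroidal 3,5-dienol ethers, and collapse with loss of the silyl group returns the enone with the axial (4R) alcohol cis to the angular methyl group, the electron-poor and monosubstituted alkenes reacting much more slowly.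

Step 8
Reactants: 12 (R)-3-bromo-2-methylpropan-1-ol
Product: 13 (S)-2-methylhexan-1-ol
Conditions: n-PrMgCl (3 equiv), Li2CuCl4 (5 mol %), THF, −20 → 20 °C; 1 M HCl work-up
Reagents that add atoms: n-propylmagnesium chloride, CCC[Mg]Cl
Why: Copper-catalysed Kumada-type sp3–sp3 coupling of the primary bromide (the first equivalent of Grignard reagent only deprotonates the hydroxyl) forms the new C–C bond away from the stereocentre, so the configuration of the pool material is carried over and only the descriptor changes from R to S through the priority rules.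

Step 9
Reactants: 13 (S)-2-methylhexan-1-ol
Product: 15 ethyl (2E,4S)-2,4-dimethyloct-2-enoate, via aldehyde 14 (not isolated)
Conditions: PhI(OAc)2 (1.1 equiv), TEMPO (10 mol %), CH2Cl2, 20 °C; then Ph3P=C(CH3)CO2Et (1.5 equiv), 40 °C
Reagents that add atoms: ethyl 2-(triphenylphosphoranylidene)propanoate, CCOC(=O)C(C)=P(c1ccccc1)(c1ccccc1)c1ccccc1
Why: Oxoammonium (TEMPO) oxidation gives the aldehyde under conditions too mild to racemize its α-stereocentre, and in-situ Wittig olefination with the stabilized α-methyl ylide gives the E trisubstituted enoate.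

Step 10
Reactants: 15 ethyl (2E,4S)-2,4-dimethyloct-2-enoate
Product: 16 (2E,4S)-2,4-dimethyloct-2-enoic acid
Conditions: LiOH (3 equiv), THF/MeOH/H2O, 40 °C; then 1 M HCl
Reagents that add atoms: lithium hydroxide, [Li+].[OH-]
Why: Saponification (acyl-oxygen ester hydrolysis) uses a base far too weak to deprotonate the γ-stereocentre or to isomerize the trisubstituted alkene.

Step 11
Reactants: 11 tert-butyl (1S,4R,7R,8aR)-4-hydroxy-8a-methyl-6-oxo-7-(prop-2-en-1-yl)-1,2,3,4,6,7,8,8a-octahydronaphthalene-1-carboxylate; 16 (2E,4S)-2,4-dimethyloct-2-enoic acid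
Product: 18 tert-butyl (1S,4R,7R,8aR)-4-{[(2E,4S)-2,4-dimethyloct-2-enoyl]oxy}-8a-methyl-6-oxo-7-(prop-2-en-1-yl)-1,2,3,4,6,7,8,8a-octahydronaphthalene-1-carboxylate, via mixed anhydride 17 (not isolated)
Conditions: 16 (1.5 equiv), 2,4,6-trichlorobenzoyl chloride, Et3N, toluene, 20 °C; then 11, DMAP, 40 °C
Reagents that add atoms: none
Why: In this Yamaguchi esterification DMAP attacks the mixed anhydride at the less hindered enoyl carbonyl and the acylpyridinium acylates the hindered axial allylic alcohol with retention at C4, while the tert-butyl ester prevents lactonization or anhydride formation at the C1 carboxyl.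

Step 12
Reactants: 18 tert-butyl (1S,4R,7R,8aR)-4-{[(2E,4S)-2,4-dimethyloct-2-enoyl]oxy}-8a-methyl-6-oxo-7-(prop-2-en-1-yl)-1,2,3,4,6,7,8,8a-octahydronaphthalene-1-carboxylate
Product: 20 tert-butyl (1S,4R,7S,8aR)-4-{[(2E,4S)-2,4-dimethyloct-2-enoyl]oxy}-8a-methyl-6-oxo-7-(2-oxoethyl)-1,2,3,4,6,7,8,8a-octahydronaphthalene-1-carboxylate, via diol 19 (not isolated)
Conditions: OsO4 (2 mol %), NaIO4 (4 equiv), 2,6-lutidine, dioxane/H2O 3:1, 20 °C
Reagents that add atoms: sodium periodate, [Na+].[O-][I](=O)(=O)=O (terminal oxidant; supplies the aldehyde oxygen through the OsO4 cycle)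
Why: In this Lemieux–Johnson oxidation OsO4 dihydroxylates the monosubstituted terminal alkene much faster than the two trisubstituted electron-poor conjugated alkenes and periodate cleaves the diol to the aldehyde, with 2,6-lutidine suppressing over-oxidation (the C7 descriptor becomes S only through the priority rules).

Step 13
Reactants: 20 tert-butyl (1S,4R,7S,8aR)-4-{[(2E,4S)-2,4-dimethyloct-2-enoyl]oxy}-8a-methyl-6-oxo-7-(2-oxoethyl)-1,2,3,4,6,7,8,8a-octahydronaphthalene-1-carboxylate
Product: 21 tert-butyl (1S,4R,7S,8aR)-4-{[(2E,4S)-2,4-dimethyloct-2-enoyl]oxy}-8a-methyl-6-oxo-7-(3-oxoprop-1-en-2-yl)-1,2,3,4,6,7,8,8a-octahydronaphthalene-1-carboxylate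
Conditions: 37% aq. CH2O (1.2 equiv), pyrrolidine (10 mol %), propionic acid (10 mol %), i-PrOH, 45 °C
Reagents that add atoms: formaldehyde, C=O
Why: Amine-catalysed α-methylenation (Mannich condensation of the aldehyde enamine with formaldehyde, then elimination of the amine) is specific for the unhindered aldehyde α-CH2 and gives the 2-substituted acrolein, while C7 stays in its thermodynamically preferred equatorial configuration.

Step 14
Reactants: 21 tert-butyl (1S,4R,7S,8aR)-4-{[(2E,4S)-2,4-dimethyloct-2-enoyl]oxy}-8a-methyl-6-oxo-7-(3-oxoprop-1-en-2-yl)-1,2,3,4,6,7,8,8a-octahydronaphthalene-1-carboxylate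
Product: 22 integric acid [(1S,4R,7S,8aR)-4-{[(2E,4S)-2,4-dimethyloct-2-enoyl]oxy}-8a-methyl-6-oxo-7-(3-oxoprop-1-en-2-yl)-1,2,3,4,6,7,8,8a-octahydronaphthalene-1-carboxylic acid]
Conditions: TFA/CH2Cl2 1:4, 0 → 20 °C
Reagents that add atoms: none
Why: Acidolysis of the tert-butyl ester (E1 loss of isobutene) frees the carboxylic acid without base, so the secondary allylic ester, the enal and the enone are left untouched.

**Compound list**
1 | 2-methylcyclopentane-1,3-dione | CC1C(=O)CCC1=O | starting material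
2 | but-3-en-2-one (methyl vinyl ketone) | CC(=O)C=C | starting material
3 | 2-methyl-2-(3-oxobutyl)cyclopentane-1,3-dione | CC(=O)CCC1(C)C(=O)CCC1=O | intermediate
4 | (3aS,7aS)-3a-hydroxy-7a-methylhexahydro-1H-indene-1,5(4H)-dione | O=C1CC[C@@]2(C)[C@@](O)(C1)CCC2=O | intermediate
5 | (7aS)-7a-methyl-2,3,7,7a-tetrahydro-1H-indene-1,5(6H)-dione | O=C1CC[C@@]2(C)C(=C1)CCC2=O | intermediate
6 | tert-butyl 2-diazo-2-[(1S,7aS)-1-hydroxy-7a-methyl-5-oxo-2,3,5,6,7,7a-hexahydro-1H-inden-1-yl]acetate | O=C1CC[C@@]2(C)C(=C1)CC[C@@]2(O)C(=[N+]=[N-])C(=O)OC(C)(C)C | intermediate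
7 | tert-butyl (8aS)-8a-methyl-6-oxo-3,4,6,7,8,8a-hexahydronaphthalene-1-carboxylate | O=C1CC[C@@]2(C)C(=C1)CCC=C2C(=O)OC(C)(C)C | intermediate
8 | tert-butyl (7R,8aS)-8a-methyl-6-oxo-7-(prop-2-en-1-yl)-3,4,6,7,8,8a-hexahydronaphthalene-1-carboxylate | C=CC[C@@H]1C[C@@]2(C)C(=CC1=O)CCC=C2C(=O)OC(C)(C)C | intermediate
9 | tert-butyl (7R,8aS)-6-[(tert-butyldimethylsilyl)oxy]-8a-methyl-7-(prop-2-en-1-yl)-3,7,8,8a-tetrahydronaphthalene-1-carboxylate | C=CC[C@@H]1C[C@@]2(C)C(C=C1O[Si](C)(C)C(C)(C)C)=CCC=C2C(=O)OC(C)(C)C | intermediate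
10 | tert-butyl (1S,7R,8aR)-6-[(tert-butyldimethylsilyl)oxy]-8a-methyl-7-(prop-2-en-1-yl)-1,2,3,7,8,8a-hexahydronaphthalene-1-carboxylate | C=CC[C@@H]1C[C@@]2(C)C(C=C1O[Si](C)(C)C(C)(C)C)=CCC[C@@H]2C(=O)OC(C)(C)C | intermediate
11 | tert-butyl (1S,4R,7R,8aR)-4-hydroxy-8a-methyl-6-oxo-7-(prop-2-en-1-yl)-1,2,3,4,6,7,8,8a-octahydronaphthalene-1-carboxylate | C=CC[C@@H]1C[C@@]2(C)C(=CC1=O)[C@H](O)CC[C@@H]2C(=O)OC(C)(C)C | intermediate
12 | (R)-3-bromo-2-methylpropan-1-ol | OC[C@@H](C)CBr | starting material
13 | (S)-2-methylhexan-1-ol | OC[C@@H](C)CCCC | intermediate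
14 | (S)-2-methylhexanal | O=C[C@@H](C)CCCC | intermediate
15 | ethyl (2E,4S)-2,4-dimethyloct-2-enoate | CCOC(=O)/C(C)=C/[C@@H](C)CCCC | intermediate
16 | (2E,4S)-2,4-dimethyloct-2-enoic acid | OC(=O)/C(C)=C/[C@@H](C)CCCC | intermediate
17 | (2E,4S)-2,4-dimethyloct-2-enoic 2,4,6-trichlorobenzoic anhydride | O=C(OC(=O)/C(C)=C/[C@@H](C)CCCC)c1c(Cl)cc(Cl)cc1Cl | intermediate
18 | tert-butyl (1S,4R,7R,8aR)-4-{[(2E,4S)-2,4-dimethyloct-2-enoyl]oxy}-8a-methyl-6-oxo-7-(prop-2-en-1-yl)-1,2,3,4,6,7,8,8a-octahydronaphthalene-1-carboxylate | C=CC[C@@H]1C[C@@]2(C)C(=CC1=O)[C@H](OC(=O)/C(C)=C/[C@@H](C)CCCC)CC[C@@H]2C(=O)OC(C)(C)C | intermediate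
19 | tert-butyl (1S,4R,7S,8aR)-7-(2,3-dihydroxypropyl)-4-{[(2E,4S)-2,4-dimethyloct-2-enoyl]oxy}-8a-methyl-6-oxo-1,2,3,4,6,7,8,8a-octahydronaphthalene-1-carboxylate (both epimers at the secondary carbinol) | OCC(O)C[C@@H]1C[C@@]2(C)C(=CC1=O)[C@H](OC(=O)/C(C)=C/[C@@H](C)CCCC)CC[C@@H]2C(=O)OC(C)(C)C | intermediate
20 | tert-butyl (1S,4R,7S,8aR)-4-{[(2E,4S)-2,4-dimethyloct-2-enoyl]oxy}-8a-methyl-6-oxo-7-(2-oxoethyl)-1,2,3,4,6,7,8,8a-octahydronaphthalene-1-carboxylate | O=CC[C@@H]1C[C@@]2(C)C(=CC1=O)[C@H](OC(=O)/C(C)=C/[C@@H](C)CCCC)CC[C@@H]2C(=O)OC(C)(C)C | intermediate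
21 | tert-butyl (1S,4R,7S,8aR)-4-{[(2E,4S)-2,4-dimethyloct-2-enoyl]oxy}-8a-methyl-6-oxo-7-(3-oxoprop-1-en-2-yl)-1,2,3,4,6,7,8,8a-octahydronaphthalene-1-carboxylate | C=C(C=O)[C@@H]1C[C@@]2(C)C(=CC1=O)[C@H](OC(=O)/C(C)=C/[C@@H](C)CCCC)CC[C@@H]2C(=O)OC(C)(C)C | intermediate
22 | integric acid, (1S,4R,7S,8aR)-4-{[(2E,4S)-2,4-dimethyloct-2-enoyl]oxy}-8a-methyl-6-oxo-7-(3-oxoprop-1-en-2-yl)-1,2,3,4,6,7,8,8a-octahydronaphthalene-1-carboxylic acid | C=C(C=O)[C@@H]1C[C@@]2(C)C(=CC1=O)[C@H](OC(=O)/C(C)=C/[C@@H](C)CCCC)CC[C@@H]2C(=O)O | target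

**Step count and risks**

Total step count: 14 (11 on the core, 3 for the side-chain acid). Longest linear sequence: 11 steps (steps 1–7 and 11–14).

Most likely to fail, first: step 3, the proposed reductive vinyl-cation ring expansion. The silane may capture the unrearranged exocyclic cation, the ring methylene may migrate instead of the quaternary carbon, or the tert-butyl ester may be lost. The fallback uses known chemistry, sets out from 6 and comes back at 7. Rh2(OAc)4 (1 mol %, CH2Cl2, 20 °C) converts 6 into the rhodium carbenoid, which undergoes the known 1,2-alkyl shift and ring expansion of β-hydroxy-α-diazo esters. The more substituted ring carbon is expected to migrate, and this gives the β-keto ester tert-butyl (8aS)-2-hydroxy-8a-methyl-6-oxo-3,4,6,7,8,8a-hexahydronaphthalene-1-carboxylate F1 (drawn as its enol; a regioisomer from methylene migration would be separated here). NaH and PhNTf2 (THF, 0 °C) then convert the β-keto ester, far more acidic than the enone, into the enol triflate tert-butyl (8aS)-8a-methyl-6-oxo-2-[(trifluoromethanesulfonyl)oxy]-3,4,6,7,8,8a-hexahydronaphthalene-1-carboxylate F2. Palladium-catalysed formate reduction (Pd(OAc)2, PPh3, Bu3N, HCO2H, DMF, 60 °C) removes the triflate and gives 7, at the cost of two extra steps.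

Second: step 6, the SmI2 reduction. The silyl dienol ether may not survive, or protonation at C1 may give the wrong epimer. The fallback sets out from 8 and comes back at 10, replacing electron transfer on the masked enone by a redox relay. Luche reduction (NaBH4, CeCl3·7H2O, MeOH, −78 °C) turns the enone of 8 into the allylic alcohol tert-butyl (6S,7R,8aS)-6-hydroxy-8a-methyl-7-(prop-2-en-1-yl)-3,4,6,7,8,8a-hexahydronaphthalene-1-carboxylate F3. Mg turnings in MeOH then reduce the enoate, now the only conjugated acceptor, to tert-butyl (1S,6S,7R,8aR)-6-hydroxy-8a-methyl-7-(prop-2-en-1-yl)-1,2,3,4,6,7,8,8a-octahydronaphthalene-1-carboxylate F4. MnO2 (CH2Cl2, 20 °C) reoxidizes the allylic alcohol to the enone tert-butyl (1S,7R,8aR)-8a-methyl-6-oxo-7-(prop-2-en-1-yl)-1,2,3,4,6,7,8,8a-octahydronaphthalene-1-carboxylate F5. Silylation as in step 5 (TBSOTf, Et3N) gives 10.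

Third: step 7, the γ-hydroxylation. Oxygen may be delivered from the α face, giving the equatorial C4 epimer. The fallback sets out from 10 and comes back at 18, changing how the C4–O ester bond and its configuration are made. If the oxidation gives mainly tert-butyl (1S,4S,7R,8aR)-4-hydroxy-8a-methyl-6-oxo-7-(prop-2-en-1-yl)-1,2,3,4,6,7,8,8a-octahydronaphthalene-1-carboxylate F6, this alcohol is not acylated with retention. It is instead coupled with 16 under Mitsunobu conditions (PPh3, DIAD, toluene, 0 → 20 °C), an SN2 esterification that inverts C4 and gives 18 directly, bypassing 11. With a mixed outcome both epimers converge on 18, 11 through step 11 and F6 through the Mitsunobu reaction.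

**Further compounds**
F1 | step 3 | tert-butyl (8aS)-2-hydroxy-8a-methyl-6-oxo-3,4,6,7,8,8a-hexahydronaphthalene-1-carboxylate (enol form of the β-keto ester) | O=C1CC[C@@]2(C)C(=C1)CCC(O)=C2C(=O)OC(C)(C)C
F2 | step 3 | tert-butyl (8aS)-8a-methyl-6-oxo-2-[(trifluoromethanesulfonyl)oxy]-3,4,6,7,8,8a-hexahydronaphthalene-1-carboxylate | O=C1CC[C@@]2(C)C(=C1)CCC(OS(=O)(=O)C(F)(F)F)=C2C(=O)OC(C)(C)C
F3 | step 6 | tert-butyl (6S,7R,8aS)-6-hydroxy-8a-methyl-7-(prop-2-en-1-yl)-3,4,6,7,8,8a-hexahydronaphthalene-1-carboxylate | C=CC[C@@H]1C[C@@]2(C)C(=C[C@H]1O)CCC=C2C(=O)OC(C)(C)C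
F4 | step 6 | tert-butyl (1S,6S,7R,8aR)-6-hydroxy-8a-methyl-7-(prop-2-en-1-yl)-1,2,3,4,6,7,8,8a-octahydronaphthalene-1-carboxylate | C=CC[C@@H]1C[C@@]2(C)C(=C[C@H]1O)CCC[C@@H]2C(=O)OC(C)(C)C
F5 | step 6 | tert-butyl (1S,7R,8aR)-8a-methyl-6-oxo-7-(prop-2-en-1-yl)-1,2,3,4,6,7,8,8a-octahydronaphthalene-1-carboxylate | C=CC[C@@H]1C[C@@]2(C)C(=CC1=O)CCC[C@@H]2C(=O)OC(C)(C)C
F6 | step 7 | tert-butyl (1S,4S,7R,8aR)-4-hydroxy-8a-methyl-6-oxo-7-(prop-2-en-1-yl)-1,2,3,4,6,7,8,8a-octahydronaphthalene-1-carboxylate | C=CC[C@@H]1C[C@@]2(C)C(=CC1=O)[C@@H](O)CC[C@@H]2C(=O)OC(C)(C)C
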